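The flavonol is cut at the O1–C8a bond of ring C. In ring A, C5, C7 and C8a sit ortho, para and ortho to C4a, the carbon that carries the C4 carbonyl, so a 2,4,6-trifluorobenzoyl unit can stand in for the phloroglucinol ring. In one operation the enolate oxygen of a 2-allyloxy-1,3-diketone displaces one ortho fluoride, closing ring C and leaving the C5 and C7 fluorides activated for exchange by allyl oxide. The precursor is that diketone, assembled by C-aroylation of an α-allyloxy ketone carrying the 4-allyloxy-3-prenylphenyl ring B. All four oxygens end as allyl ethers, cleaved together by zerovalent palladium without touching the prenyl group.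

Key step: step 6

Remark: the target has no stereocentre. In step 7 the C7 fluoride (para to the C4 carbonyl) is assumed to be exchanged before the C5 fluoride in DMF; either order leads to the same product. Prenyl means 3-methylbut-2-en-1-yl.

Step 1
Reactants: 1 4-bromophenol; 2 prenyl bromide (1-bromo-3-methylbut-2-ene)
Product: 3 4-bromo-2-(3-methylbut-2-en-1-yl)phenol
Conditions: NaH, toluene, 0 °C to rt
Reagents that add atoms: none
Why: Ortho C-alkylation of a sodium phenoxide in a non-polar solvent: in toluene the tight sodium phenoxide ion pair shields oxygen, so prenyl bromide is taken up at the ring carbon next to it, and bromine blocks the para position.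

Step 2
Reactants: 3 4-bromo-2-(3-methylbut-2-en-1-yl)phenol; 4 allyl bromide
Product: 5 1-(allyloxy)-4-bromo-2-(3-methylbut-2-en-1-yl)benzene
Conditions: K2CO3, acetone, reflux
Reagents that add atoms: none
Why: Williamson ether synthesis: the potassium phenoxide formed by K2CO3 in acetone is alkylated at oxygen by the primary allylic bromide, and neither the aryl bromide nor the prenyl alkene reacts.

Step 3
Reactants: 6 allyl alcohol; 7 2-chloro-N-methoxy-N-methylacetamide
Product: 8 2-(allyloxy)-N-methoxy-N-methylacetamide
Conditions: NaH, THF, 0 °C; then 7, 0 °C to rt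
Reagents that add atoms: none
Why: Williamson ether synthesis: NaOCH2CH=CH2 displaces chloride from the α-chloro amide by SN2, which is much faster than addition of the alkoxide to the N-methoxy-N-methylamide carbonyl at 0 °C.

Step 4
Reactants: 5 1-(allyloxy)-4-bromo-2-(3-methylbut-2-en-1-yl)benzene; 8 2-(allyloxy)-N-methoxy-N-methylacetamide
Product: 10 2-(allyloxy)-1-[4-(allyloxy)-3-(3-methylbut-2-en-1-yl)phenyl]ethan-1-one, via aryllithium 9 (not isolated)
Conditions: n-BuLi, THF, −78 °C; then 8, −78 to 0 °C; aq. NH4Cl
Reagents that add atoms: none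
Why: Bromine–lithium exchange followed by Weinreb ketone synthesis: exchange at −78 °C outpaces any attack on the allyl ether or the prenyl group, and the chelated tetrahedral lithium adduct holds until work-up, so the aryllithium adds only once.

Step 5
Reactants: 10 2-(allyloxy)-1-[4-(allyloxy)-3-(3-methylbut-2-en-1-yl)phenyl]ethan-1-one; 11 2,4,6-trifluorobenzoyl chloride
Product: 12 2-(allyloxy)-1-[4-(allyloxy)-3-(3-methylbut-2-en-1-yl)phenyl]-3-(2,4,6-trifluorophenyl)propane-1,3-dione
Conditions: MgBr2·OEt2, iPr2NEt, CH2Cl2, 0 °C to rt; dilute aqueous acid work-up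
Reagents that add atoms: none
Why: Crossed Claisen-type C-acylation under soft enolisation: MgBr2 chelates the ketone and the α-ether oxygen, iPr2NEt then forms the magnesium enolate, which is acylated at carbon by the acid chloride, and the resulting magnesium diketonate chelate resists a second acylation while the covalent magnesium enolate is too short-lived at 0 °C for an allyl shift.

Step 6
Reactants: 12 2-(allyloxy)-1-[4-(allyloxy)-3-(3-methylbut-2-en-1-yl)phenyl]-3-(2,4,6-trifluorophenyl)propane-1,3-dione
Product: 13 3-(allyloxy)-2-[4-(allyloxy)-3-(3-methylbut-2-en-1-yl)phenyl]-5,7-difluoro-4H-chromen-4-one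
Conditions: K2CO3, DMF (0.02 M), rt to 50 °C
Reagents that add atoms: none
Why: K2CO3 removes the C2–H of 12 and the diketonate oxygen on the carbonyl that carries ring B adds to an ortho C–F carbon of the trifluorophenyl ring (the future C8a), giving a Meisenheimer anion whose charge runs onto C4a and into the C4 carbonyl, after which loss of fluoride completes the O1–C8a bond. The closest known reaction type is the base-mediated intramolecular SNAr cyclisation of 1-(2-fluoroaryl)-1,3-diketones to chromones, the oxygen analogue of the ring closure used for fluoroquinolones. Ring C closes as a six-membered ring by addition–elimination at the sp2 carbon C8a, formally 6-endo-trig with respect to the C4a=C8a bond of this vinylogous acyl fluoride (6-exo-trig if the C8a=C8 bond is counted), both allowed by the Baldwin rules. No stereocentre is formed, and the only one in 12, the enolisable C2–H carbon, becomes the sp2 carbon C3. The step needs attack through oxygen at an ortho fluoride ahead of intermolecular displacement and ahead of an allyl shift in the enolate: carbon attack could only close a four-membered ring, the para fluoride is out of reach, the two ortho fluorides are interchanged by rotation about the aryl–carbonyl bond so either gives 13, dilution favours ring closure, and the charge spread over both carbonyls makes the diketonate a poor partner for O-to-C allyl migration at 50 °C or below.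

Step 7
Reactants: 13 3-(allyloxy)-2-[4-(allyloxy)-3-(3-methylbut-2-en-1-yl)phenyl]-5,7-difluoro-4H-chromen-4-one; 6 allyl alcohol
Product: 15 3,5,7-tris(allyloxy)-2-[4-(allyloxy)-3-(3-methylbut-2-en-1-yl)phenyl]-4H-chromen-4-one, via 7-allyloxy-5-fluoro flavone 14 (not isolated)
Conditions: allyl alcohol (3 equiv), NaH (2.5 equiv), THF, 0 °C; then 13 in DMF, 0 to 50 °C
Reagents that add atoms: allyl alcohol (second equivalent), C=CCO
Why: Twofold nucleophilic aromatic substitution by addition–elimination: one equivalent of NaOCH2CH=CH2 displaces the C7 fluoride para to the C4 carbonyl and a second equivalent displaces the C5 fluoride ortho to it, each through a Meisenheimer anion stabilised by that carbonyl, the new C7 allyloxy group lying meta to C5 and so not deactivating it, while addition of alkoxide at C2 is reversible and leads back to the flavone.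

Step 8
Reactants: 15 3,5,7-tris(allyloxy)-2-[4-(allyloxy)-3-(3-methylbut-2-en-1-yl)phenyl]-4H-chromen-4-one
Product: 16 isolicoflavonol
Conditions: Pd(PPh3)4 (cat.), morpholine, degassed THF, rt
Reagents that add atoms: none
Why: Tsuji–Trost deallylation: zerovalent palladium ionises each allyl aryl or allyl enol ether to a π-allyl palladium complex and a phenoxide, morpholine captures the allyl group irreversibly, and the carbon-bound prenyl group, which has no leaving group, is left alone.

Compound list
1 | 4-bromophenol | Oc1ccc(Br)cc1 | starting material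
2 | prenyl bromide (1-bromo-3-methylbut-2-ene) | CC(C)=CCBr | starting material
3 | 4-bromo-2-(3-methylbut-2-en-1-yl)phenol | CC(C)=CCc1cc(Br)ccc1O | intermediate
4 | allyl bromide | C=CCBr | starting material
5 | 1-(allyloxy)-4-bromo-2-(3-methylbut-2-en-1-yl)benzene | CC(C)=CCc1cc(Br)ccc1OCC=C | intermediate
6 | allyl alcohol | C=CCO | starting material
7 | 2-chloro-N-methoxy-N-methylacetamide | CON(C)C(=O)CCl | starting material
8 | 2-(allyloxy)-N-methoxy-N-methylacetamide | C=CCOCC(=O)N(C)OC | intermediate
9 | [4-(allyloxy)-3-(3-methylbut-2-en-1-yl)phenyl]lithium (aryllithium, not isolated) | [Li]c1ccc(OCC=C)c(CC=C(C)C)c1 | intermediate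
10 | 2-(allyloxy)-1-[4-(allyloxy)-3-(3-methylbut-2-en-1-yl)phenyl]ethan-1-one | C=CCOCC(=O)c1ccc(OCC=C)c(CC=C(C)C)c1 | intermediate
11 | 2,4,6-trifluorobenzoyl chloride | O=C(Cl)c1c(F)cc(F)cc1F | starting material
12 | 2-(allyloxy)-1-[4-(allyloxy)-3-(3-methylbut-2-en-1-yl)phenyl]-3-(2,4,6-trifluorophenyl)propane-1,3-dione (racemic, keto and enol forms) | C=CCOC(C(=O)c1ccc(OCC=C)c(CC=C(C)C)c1)C(=O)c1c(F)cc(F)cc1F | intermediate
13 | 3-(allyloxy)-2-[4-(allyloxy)-3-(3-methylbut-2-en-1-yl)phenyl]-5,7-difluoro-4H-chromen-4-one | C=CCOc1c(-c2ccc(OCC=C)c(CC=C(C)C)c2)oc2cc(F)cc(F)c2c1=O | intermediate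
14 | 3,7-bis(allyloxy)-2-[4-(allyloxy)-3-(3-methylbut-2-en-1-yl)phenyl]-5-fluoro-4H-chromen-4-one (7-allyloxy-5-fluoro flavone, not isolated) | C=CCOc1cc(F)c2c(c1)oc(-c1ccc(OCC=C)c(CC=C(C)C)c1)c(OCC=C)c2=O | intermediate
15 | 3,5,7-tris(allyloxy)-2-[4-(allyloxy)-3-(3-methylbut-2-en-1-yl)phenyl]-4H-chromen-4-one | C=CCOc1cc(OCC=C)c2c(c1)oc(-c1ccc(OCC=C)c(CC=C(C)C)c1)c(OCC=C)c2=O | intermediate
16 | isolicoflavonol, 3,5,7-trihydroxy-2-[4-hydroxy-3-(3-methylbut-2-en-1-yl)phenyl]-4H-chromen-4-one | CC(C)=CCc1cc(-c2oc3cc(O)cc(O)c3c(=O)c2O)ccc1O | target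

Total step count: 8.
Longest linear sequence: 7 steps (steps 1, 2, 4, 5, 6, 7 and 8, from 4-bromophenol 1); step 3 is a one-step side branch.

Steps most likely to fail

Step 6 (key step). If the fluoride displacement needs heating, migration of the allyl group from oxygen to carbon within the diketonate (a [2,3]- or [3,3]-sigmatropic shift) could outrun ring closure. The fallback sets out from 5 and returns at 16; it replaces the allyl group on the C3 oxygen by a methoxymethyl group, which cannot migrate, at the cost of one more deprotection. 2-Hydroxy-N-methoxy-N-methylacetamide would be treated with chloromethyl methyl ether and iPr2NEt in CH2Cl2 to give N-methoxy-2-(methoxymethoxy)-N-methylacetamide F1. Aryllithium 9, made from 5 as in step 4, would be acylated with F1 to give 1-[4-(allyloxy)-3-(3-methylbut-2-en-1-yl)phenyl]-2-(methoxymethoxy)ethan-1-one F2. Aroylation with 11 under the conditions of step 5 would give the 2-(methoxymethoxy)-1,3-diketone F3. K2CO3 in DMF should then close ring C with no shift possible, giving the 5,7-difluoro-3-(methoxymethoxy)flavone F4. Two or more equivalents of NaOCH2CH=CH2 would exchange the fluorides through the 7-allyloxy-5-fluoro flavone F5 (not isolated) to the 5,7-bis(allyloxy) flavone F6. HCl in methanol at rt would cleave the acetal while the ring B oxygen is still allylated, so that no free phenol sits next to the prenyl group under acid, giving the 3-hydroxyflavone F7. Pd(PPh3)4 with morpholine would then remove the three allyl groups to give 16.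

Step 5. Acylation at the enolate oxygen, or a second acylation of the diketonate, could give enol esters in place of the C-aroylated diketone. The fallback sets out from 10 and returns at 12; an aldol addition followed by oxidation replaces the acylation, so that no acid chloride meets the enolate. Ketone 10 would be deprotonated with LiN(SiMe3)2 in THF at −78 °C to the lithium (Z)-enolate F8 (not isolated), which would add to 2,4,6-trifluorobenzaldehyde to give the β-hydroxy ketone F9 as a mixture of diastereomers. Oxidation with Dess–Martin periodinane in CH2Cl2 would then give 12, in which the carbinol centre is gone and the remaining centre is enolisable.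

Step 1. Alkylation at oxygen and double alkylation could compete with ortho C-prenylation and leave little of 3. The fallback sets out from 1 and returns at 3; the prenyl group is built from an allyl group placed by a Claisen rearrangement. Phenol 1 would be O-allylated with 4 and K2CO3 in acetone to allyl 4-bromophenyl ether F10. Heating in N,N-diethylaniline at about 200 °C would give 2-allyl-4-bromophenol F11 by aromatic Claisen rearrangement, the para position being blocked. Cross-metathesis with 2-methylbut-2-ene and the second-generation Grubbs catalyst in CH2Cl2 at 40 °C would convert the allyl into the prenyl group, giving 3.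

Further compounds
F1 | step 6 | N-methoxy-2-(methoxymethoxy)-N-methylacetamide | COCOCC(=O)N(C)OC
F2 | step 6 | 1-[4-(allyloxy)-3-(3-methylbut-2-en-1-yl)phenyl]-2-(methoxymethoxy)ethan-1-one | COCOCC(=O)c1ccc(OCC=C)c(CC=C(C)C)c1
F3 | step 6 | 1-[4-(allyloxy)-3-(3-methylbut-2-en-1-yl)phenyl]-2-(methoxymethoxy)-3-(2,4,6-trifluorophenyl)propane-1,3-dione (racemic) | COCOC(C(=O)c1ccc(OCC=C)c(CC=C(C)C)c1)C(=O)c1c(F)cc(F)cc1F
F4 | step 6 | 2-[4-(allyloxy)-3-(3-methylbut-2-en-1-yl)phenyl]-5,7-difluoro-3-(methoxymethoxy)-4H-chromen-4-one | COCOc1c(-c2ccc(OCC=C)c(CC=C(C)C)c2)oc2cc(F)cc(F)c2c1=O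
F5 | step 6 | 7-(allyloxy)-2-[4-(allyloxy)-3-(3-methylbut-2-en-1-yl)phenyl]-5-fluoro-3-(methoxymethoxy)-4H-chromen-4-one (not isolated) | COCOc1c(-c2ccc(OCC=C)c(CC=C(C)C)c2)oc2cc(OCC=C)cc(F)c2c1=O
F6 | step 6 | 5,7-bis(allyloxy)-2-[4-(allyloxy)-3-(3-methylbut-2-en-1-yl)phenyl]-3-(methoxymethoxy)-4H-chromen-4-one | COCOc1c(-c2ccc(OCC=C)c(CC=C(C)C)c2)oc2cc(OCC=C)cc(OCC=C)c2c1=O
F7 | step 6 | 5,7-bis(allyloxy)-2-[4-(allyloxy)-3-(3-methylbut-2-en-1-yl)phenyl]-3-hydroxy-4H-chromen-4-one | Oc1c(-c2ccc(OCC=C)c(CC=C(C)C)c2)oc2cc(OCC=C)cc(OCC=C)c2c1=O
F8 | step 5 | lithium (Z)-2-(allyloxy)-1-[4-(allyloxy)-3-(3-methylbut-2-en-1-yl)phenyl]ethen-1-olate (not isolated) | [Li]O/C(=C\OCC=C)c1ccc(OCC=C)c(CC=C(C)C)c1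
F9 | step 5 | 2-(allyloxy)-1-[4-(allyloxy)-3-(3-methylbut-2-en-1-yl)phenyl]-3-hydroxy-3-(2,4,6-trifluorophenyl)propan-1-one (mixture of diastereomers, racemic) | C=CCOC(C(O)c1c(F)cc(F)cc1F)C(=O)c1ccc(OCC=C)c(CC=C(C)C)c1
F10 | step 1 | allyl 4-bromophenyl ether | C=CCOc1ccc(Br)cc1
F11 | step 1 | 2-allyl-4-bromophenol | C=CCc1cc(Br)ccc1O
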